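## Retrosynthetic overview

1. The target comes from allylic CH3 → CHO oxidation and phenol desilylation of O-silyl ferutinin. That ester comes from jaeschkeanadiol, a 4-iodophenol silyl ether and CO by Pd carbonylative esterification.
2. Jaeschkeanadiol comes from OH-directed reduction of a hydroazulenone ketol. The ketol comes from the key step, a one-carbon ring expansion of a trans-hydrindenone ketol (CH2 insertion with a 1,2-alkenyl shift, six → seven).
3. The hydrindenone ketol comes from isopropyl addition to the silyl enol ether of a bicyclic 1,3-diketone. The angular methyl controls the carbinol carbon, and the carbinol then controls the ring-fusion CH by equilibration.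
4. The diketone comes from ring-closing metathesis and oxidation of an aldol built from 3-allylcyclopentenone, Me3Al (asymmetric conjugate addition sets the quaternary carbon) and methacrolein.
5. Ring order: the five-membered ring is bought, the six-membered ring is closed by metathesis, and it is then expanded to the seven-membered ring.

Assumption: the ligand antipode drawn in step 2 is taken to give the (R) quaternary carbon; if the sense of induction is opposite, its mirror image is used.

## Route

Step 1
Reactants: 1 3-methoxycyclopent-2-en-1-one; 2 allylmagnesium bromide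
Product: 4 3-(prop-2-en-1-yl)cyclopent-2-en-1-one, via tertiary allylic alcohol 3 (not isolated)
Conditions: allylMgBr (1.2 equiv), THF, −78 → 0 °C; then 1 M HCl, 0 °C, 10 min
Reagents that add atoms: allylmagnesium bromide (2), C=CC[Mg]Br
Why: Stork–Danheiser-type sequence in which the Grignard reagent adds 1,2 to the vinylogous ester and brief acid treatment expels methanol with carbonyl transposition to give the β-allyl enone; no stereocentre is formed.

Step 2
Reactants: 4 3-(prop-2-en-1-yl)cyclopent-2-en-1-one; 5 trimethylaluminium; 6 methacrolein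
Product: 8 (3R)-2-(1-hydroxy-2-methylprop-2-en-1-yl)-3-methyl-3-(prop-2-en-1-yl)cyclopentan-1-one (mixture at C-2 and the carbinol carbon), via dimethylaluminium enolate 7 (not isolated)
Conditions: Me3Al (1.3 equiv), copper thiophene-2-carboxylate Cu(O2CC4H3S) (2 mol %), (S,S)-Ph2P–N[CH(CH3)(2-naphthyl)]2 (4 mol %), Et2O, −30 °C; then methacrolein (2 equiv), −78 → −40 °C
Reagents that add atoms: trimethylaluminium (5), C[Al](C)C
Why: Copper-catalysed asymmetric conjugate addition to a β-substituted cyclopentenone, in which the chiral aminophosphine selects the enone face and sets the quaternary carbon as R, followed by aldol addition of the regiodefined aluminium enolate; the two other stereocentres form as a mixture that does not matter because both are erased in steps 3 and 4.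

Step 3
Reactants: 8 (3R)-2-(1-hydroxy-2-methylprop-2-en-1-yl)-3-methyl-3-(prop-2-en-1-yl)cyclopentan-1-one
Product: 10 (7aR)-4-hydroxy-5,7a-dimethyl-1,2,7,7a-tetrahydro-3H-inden-3-one (enol form of the bicyclic 1,3-diketone), via bicyclic hydroxy ketone 9 (not isolated)
Conditions: second-generation Hoveyda–Grubbs catalyst RuCl2(SIMes)(=CH-C6H4-2-OiPr) (5 mol %), CH2Cl2, 40 °C; then Dess–Martin periodinane (1.3 equiv), 0 °C → rt, same flask
Reagents that add atoms: none
Why: Ring-closing metathesis closes the cyclohexene with its trisubstituted double bond (both ring-fusion epimers cyclise), and Dess–Martin oxidation of the allylic alcohol funnels all diastereomers into one enolised 1,3-diketone whose only stereocentre is the quaternary carbon.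

Step 4
Reactants: 10 (7aR)-4-hydroxy-5,7a-dimethyl-1,2,7,7a-tetrahydro-3H-inden-3-one; 11 isopropylmagnesium chloride
Product: 14 (3R,3aR,7aR)-3-hydroxy-5,7a-dimethyl-3-(propan-2-yl)-1,2,3,3a,7,7a-hexahydro-4H-inden-4-one (trans-fused), via trimethylsilyl dienol ether 12 (not isolated), via silylated isopropyl carbinol 13 (not isolated)
Conditions: NaH (1.0 equiv), Me3SiCl (1.05 equiv), THF, 0 °C; iPrMgCl (2 equiv), LaCl3·2LiCl (1 equiv), −78 → −20 °C; then MeOH, K2CO3 (0.2 equiv), 0 °C → rt
Reagents that add atoms: isopropylmagnesium chloride (11), CC(C)[Mg]Cl; chlorotrimethylsilane, C[Si](C)(C)Cl (silicon present in 12 and 13 only)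
Why: O-silylation masks the acidic diketone as a vinylogous silyl ester, the lanthanum-assisted Grignard 1,2-addition reaches the five-ring carbonyl from the face opposite the angular methyl while the ring-fusion carbon is still planar (sets C-3 as R, OH cis to methyl), and basic methanolysis frees the ketone and equilibrates C-3a by keto–enol epimerisation to the trans-fused R epimer, favoured because the acyl carbon then lies anti to isopropyl and accepts a hydrogen bond from the cis hydroxyl.

Step 5
Reactants: 14 (3R,3aR,7aR)-3-hydroxy-5,7a-dimethyl-3-(propan-2-yl)-1,2,3,3a,7,7a-hexahydro-4H-inden-4-one; 15 (trimethylsilyl)diazomethane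
Product: 17 (3R,3aR,8aR)-3-hydroxy-6,8a-dimethyl-3-(propan-2-yl)-2,3,3a,5,8,8a-hexahydroazulen-4(1H)-one, via alpha-silyl ketone 16 (not isolated)
Conditions: Me3SiCHN2 (1.5 equiv), Sc(OTf)3 (10 mol %), CH2Cl2, −40 → 0 °C; then AcOH–H2O–THF, 0 °C
Reagents that add atoms: (trimethylsilyl)diazomethane (15), C[Si](C)(C)C=[N+]=[N-]
Why: Proposed new method: Sc(OTf)3, chelated by the tertiary OH and the enone oxygen, activates the carbonyl for 1,2-attack of the diazo carbon, and the β-oxido diazonium ion loses N2 with a 1,2-shift of the alkenyl carbon C-5 rather than the tertiary C-3a, because the π bond assists the shift and the rotamer placing N2 anti to C-3a presses the Me3Si group against that crowded carbon, so the six-membered ring grows to the seven-membered β,γ-enone (the α-silyl group blocks a second insertion and leaves by kinetic α-protonation of the dienol, no stereocentre is touched); the closest known reaction type is the Lewis acid-catalysed Büchner–Curtius–Schlotterbeck (Tiffeneau–Demjanov-type) homologation of saturated cycloalkanones with Me3SiCHN2, not yet shown on a β'-hydroxy cyclohexenone with alkenyl migration.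

Step 6
Reactants: 17 (3R,3aR,8aR)-3-hydroxy-6,8a-dimethyl-3-(propan-2-yl)-2,3,3a,5,8,8a-hexahydroazulen-4(1H)-one
Product: 18 (3R,3aS,4S,8aR)-6,8a-dimethyl-3-(propan-2-yl)-1,2,3,3a,4,5,8,8a-octahydroazulene-3,4-diol (jaeschkeanadiol)
Conditions: Me4NBH(OAc)3 (5 equiv), MeCN–AcOH 1:1, −30 °C
Reagents that add atoms: none
Why: Hydroxyl-directed (Evans–Saksena-type) reduction in which the tertiary OH exchanges an acetate on boron and delivers hydride intramolecularly to the ketone face on its own side (the face of the angular methyl), setting C-4 as S, while the isolated alkene and the epimerisable C-3a are untouched in the weakly acidic medium.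

Step 7
Reactants: 18 jaeschkeanadiol; 19 tert-butyl(4-iodophenoxy)dimethylsilane; 20 carbon monoxide
Product: 21 (3R,3aS,4S,8aR)-3-hydroxy-6,8a-dimethyl-3-(propan-2-yl)-1,2,3,3a,4,5,8,8a-octahydroazulen-4-yl 4-[(tert-butyldimethylsilyl)oxy]benzoate
Conditions: 19 (1.5 equiv), Pd(OAc)2 (5 mol %), Xantphos (6 mol %), CO (1 atm), Et3N (3 equiv), DMAP (0.5 equiv), toluene, 80 °C
Reagents that add atoms: carbon monoxide (20), [C-]#[O+]
Why: Palladium-catalysed alkoxycarbonylation (Heck carbonylation), where oxidative addition of the aryl iodide, CO insertion and DMAP-relayed acyl transfer esterify the secondary alcohol with retention at C-4, the tertiary alcohol being too hindered to react and the phenol being masked.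

Step 8
Reactants: 21 silyl-protected ferutinin
Product: 23 (3R,3aS,4S,8aR)-6-formyl-3-hydroxy-8a-methyl-3-(propan-2-yl)-1,2,3,3a,4,5,8,8a-octahydroazulen-4-yl 4-hydroxybenzoate (target), via silyl-protected enal 22 (not isolated)
Conditions: SeO2 (1.2 equiv), 1,4-dioxane, 80 °C; then KHF2 (2 equiv), MeOH, rt, same flask
Reagents that add atoms: selenium dioxide, O=[Se]=O
Why: Riley allylic oxidation (ene reaction then 2,3-shift) attacks the more substituted alkene terminus and there the methyl group lying trans to the ring chain, the competing ring CH2 being shielded and deactivated by the neighbouring aroyloxy group, and runs on to the conjugated aldehyde, after which KHF2 cleaves only the phenolic silyl ether; no stereocentre is affected.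

## Compound list

1 | 3-methoxycyclopent-2-en-1-one | COC1=CC(=O)CC1 | starting material
2 | allylmagnesium bromide | C=CC[Mg]Br | starting material
3 | 3-methoxy-1-(prop-2-en-1-yl)cyclopent-2-en-1-ol | COC1=CC(O)(CC=C)CC1 | intermediate
4 | 3-(prop-2-en-1-yl)cyclopent-2-en-1-one | C=CCC1=CC(=O)CC1 | intermediate
5 | trimethylaluminium | C[Al](C)C | starting material
6 | methacrolein | CC(=C)C=O | starting material
7 | dimethyl{[(3R)-3-methyl-3-(prop-2-en-1-yl)cyclopent-1-en-1-yl]oxy}aluminium | C[Al](C)OC1=C[C@@](C)(CC=C)CC1 | intermediate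
8 | (3R)-2-(1-hydroxy-2-methylprop-2-en-1-yl)-3-methyl-3-(prop-2-en-1-yl)cyclopentan-1-one | O=C1CC[C@](C)(CC=C)C1C(O)C(C)=C | intermediate
9 | (7aR)-4-hydroxy-5,7a-dimethyl-1,2,3a,4,7,7a-hexahydro-3H-inden-3-one (diastereomer mixture) | O=C1CC[C@]2(C)CC=C(C)C(O)C12 | intermediate
10 | (7aR)-4-hydroxy-5,7a-dimethyl-1,2,7,7a-tetrahydro-3H-inden-3-one | O=C1CC[C@]2(C)CC=C(C)C(O)=C12 | intermediate
11 | isopropylmagnesium chloride | CC(C)[Mg]Cl | starting material
12 | (7aR)-5,7a-dimethyl-4-[(trimethylsilyl)oxy]-1,2,7,7a-tetrahydro-3H-inden-3-one | O=C1CC[C@]2(C)CC=C(C)C(O[Si](C)(C)C)=C12 | intermediate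
13 | (3R,7aR)-5,7a-dimethyl-3-(propan-2-yl)-4-[(trimethylsilyl)oxy]-2,3,7,7a-tetrahydro-1H-inden-3-ol | CC(C)[C@]1(O)CC[C@]2(C)CC=C(C)C(O[Si](C)(C)C)=C21 | intermediate
14 | (3R,3aR,7aR)-3-hydroxy-5,7a-dimethyl-3-(propan-2-yl)-1,2,3,3a,7,7a-hexahydro-4H-inden-4-one | CC(C)[C@]1(O)CC[C@]2(C)CC=C(C)C(=O)[C@H]21 | intermediate
15 | (trimethylsilyl)diazomethane | C[Si](C)(C)C=[N+]=[N-] | starting material
16 | (3R,3aR,8aR)-3-hydroxy-6,8a-dimethyl-3-(propan-2-yl)-5-(trimethylsilyl)-2,3,3a,5,8,8a-hexahydroazulen-4(1H)-one | CC(C)[C@]1(O)CC[C@]2(C)CC=C(C)C([Si](C)(C)C)C(=O)[C@H]21 | intermediate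
17 | (3R,3aR,8aR)-3-hydroxy-6,8a-dimethyl-3-(propan-2-yl)-2,3,3a,5,8,8a-hexahydroazulen-4(1H)-one | CC(C)[C@]1(O)CC[C@]2(C)CC=C(C)CC(=O)[C@H]21 | intermediate
18 | jaeschkeanadiol, (3R,3aS,4S,8aR)-6,8a-dimethyl-3-(propan-2-yl)-1,2,3,3a,4,5,8,8a-octahydroazulene-3,4-diol | CC(C)[C@]1(O)CC[C@]2(C)CC=C(C)C[C@H](O)[C@H]21 | intermediate
19 | tert-butyl(4-iodophenoxy)dimethylsilane | CC(C)(C)[Si](C)(C)Oc1ccc(I)cc1 | starting material
20 | carbon monoxide | [C-]#[O+] | starting material
21 | silyl-protected ferutinin | CC(C)[C@]1(O)CC[C@]2(C)CC=C(C)C[C@H](OC(=O)c3ccc(O[Si](C)(C)C(C)(C)C)cc3)[C@H]21 | intermediate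
22 | silyl-protected enal | CC(C)[C@]1(O)CC[C@]2(C)CC=C(C=O)C[C@H](OC(=O)c3ccc(O[Si](C)(C)C(C)(C)C)cc3)[C@H]21 | intermediate
23 | (3R,3aS,4S,8aR)-6-formyl-3-hydroxy-8a-methyl-3-(propan-2-yl)-1,2,3,3a,4,5,8,8a-octahydroazulen-4-yl 4-hydroxybenzoate | CC(C)[C@]1(O)CC[C@]2(C)CC=C(C=O)C[C@H](OC(=O)c3ccc(O)cc3)[C@H]21 | target

## Step count and risks

Total step count: 8. Longest linear sequence: 8.

The three steps most likely to fail are steps 4, 5 and 8.

**Step 4.** The risks are a sluggish addition to the hindered vinylogous silyl ester, loss of water to the dienone, and retro-aldol scrambling during the equilibration. The fallback sets out from 9 and returns at 14. Step 3 is stopped after the metathesis and 9 is isolated. Its trans-fused isomers, the trans-fused hydroxy ketone F1, are separated by chromatography. Organocerium addition (iPrMgCl, CeCl3, THF, −78 °C) occurs anti to the angular methyl and gives the hydrindene diol F2. MnO2 in CH2Cl2 then oxidises only the secondary allylic alcohol to 14. In this variant the ring fusion is fixed before the addition instead of after it.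

**Step 5 (the new step).** The risks are competing migration of C-3a, epoxide formation, pyrazoline formation at the enone, and drift of the double bond into conjugation. The fallback uses known chemistry, sets out from 14 and returns at 17. PhSeCH2Li (from (PhSe)2CH2 and n-BuLi, 2.2 equiv, THF, −78 °C) adds 1,2 to the enone and gives the β-hydroxy selenide F3. Methylation at selenium (MeOTf, 2,6-di-tert-butylpyridine, CH2Cl2) followed by KHCO3 triggers the classical β-hydroxy selenide ring enlargement. This is a semipinacol rearrangement with alkenyl migration and it delivers 17.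

**Step 8.** The risks are oxidation at the ring CH2, or a stop at the allylic alcohol stage. The fallback sets out from 21 and returns at 22.
- mCPBA gives the trisubstituted epoxide F4.
- Me3SiOTf and 2,6-lutidine, then DBU and a mild acidic work-up, isomerise F4 to the exocyclic-methylene allylic alcohol F5.
- Ph3SiOReO3 (2 mol %, Et2O, 0 °C) transposes F5 to the more stable primary allylic alcohol F6.
- MnO2 oxidises F6 to 22, which is desilylated with KHF2 as in step 8.

## Further compounds

F1 | step 4 | (3aS,7aR)-4-hydroxy-5,7a-dimethyl-1,2,3a,4,7,7a-hexahydro-3H-inden-3-one (trans-fused) | O=C1CC[C@]2(C)CC=C(C)C(O)[C@H]21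
F2 | step 4 | (3R,3aS,7aR)-5,7a-dimethyl-3-(propan-2-yl)-2,3,3a,4,7,7a-hexahydro-1H-indene-3,4-diol | CC(C)[C@]1(O)CC[C@]2(C)CC=C(C)C(O)[C@H]21
F3 | step 5 | (3R,3aR,7aR)-5,7a-dimethyl-4-[(phenylselanyl)methyl]-3-(propan-2-yl)-2,3,3a,4,7,7a-hexahydro-1H-indene-3,4-diol | CC(C)[C@]1(O)CC[C@]2(C)CC=C(C)C(O)(C[Se]c3ccccc3)[C@H]21
F4 | step 8 | ring epoxide of silyl-protected ferutinin | CC(C)[C@]1(O)CC[C@]2(C)CC3OC3(C)C[C@H](OC(=O)c4ccc(O[Si](C)(C)C(C)(C)C)cc4)[C@H]21
F5 | step 8 | exocyclic-methylene secondary allylic alcohol | CC(C)[C@]1(O)CC[C@]2(C)CC(O)C(=C)C[C@H](OC(=O)c3ccc(O[Si](C)(C)C(C)(C)C)cc3)[C@H]21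
F6 | step 8 | primary allylic alcohol (hydroxymethyl analogue of 21) | CC(C)[C@]1(O)CC[C@]2(C)CC=C(CO)C[C@H](OC(=O)c3ccc(O[Si](C)(C)C(C)(C)C)cc3)[C@H]21
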